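**Retrosynthetic overview**

1. Target ⇐ oxidation of C18H2OH to CO2H; the (13S,14R)-13-hydroxy-14,15-diacetoxy side chain is installed first, on geranylgeraniol (Sharpless epoxidation, Payne opening), and carried through.
2. C3 carries no oxygen in the target: the 3-OH left by the epoxide trigger is removed by radical deoxygenation of a 3,18-cyclic thionocarbonate.
3. Key step, one flask: an acyclic (14R,15R)-epoxy diene closes ring A (C4–C5), then ring B (C10–C9), to the ent-labdan-8-yl cation; this continues through 1,2-H (C9→C8) and 1,2-CH3 (C10→C9) shifts and loses H-1, giving the ent-halim-1(10)-ene core.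
4. The epoxy diene comes from SeO2 oxidation of the terminal E-methyl and a second Sharpless epoxidation.
5. Starting material: (2E,6E,10E)-geranylgeraniol.

Assumption: bicyclic compounds use halimane/labdane numbering (C18 = the CH2O/CO2H carbon on C4, cis to H-5); acyclic ones are numbered as hexadecane derivatives (C1 = the carbinol carbon of geranylgeraniol).

**Route**

Step 1
Reactants: 1 (2E,6E,10E)-geranylgeraniol
Product: 2 [(2S,3S)-3-methyl-3-[(3E,7E)-4,8,12-trimethyltrideca-3,7,11-trien-1-yl]oxiran-2-yl]methanol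
Conditions: Ti(OiPr)4 (10 mol%), L-(+)-diisopropyl tartrate (12 mol%), t-BuOOH, 4 Å sieves, CH2Cl2, −20 °C
Reagents that add atoms: tert-butyl hydroperoxide, CC(C)(C)OO
Why: Sharpless asymmetric epoxidation: the titanium–tartrate catalyst epoxidizes only the alkene of the allylic alcohol, and L-(+)-tartrate gives the (2S,3S)-epoxide, which fixes the future C13 as S and sets up C14 for inversion in step 2.

Step 2
Reactants: 2 [(2S,3S)-3-methyl-3-[(3E,7E)-4,8,12-trimethyltrideca-3,7,11-trien-1-yl]oxiran-2-yl]methanol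
Product: 4 (2R,3S,6E,10E)-3,7,11,15-tetramethylhexadeca-6,10,14-triene-1,2,3-triol, via 1,2-epoxy-3-ol 3 (not isolated)
Conditions: 0.5 M NaOH, t-BuOH/H2O, 75 °C
Reagents that add atoms: water, O
Why: Payne rearrangement then epoxide opening: the C1 alkoxide displaces the oxirane oxygen at C2 with inversion (SN2) to give terminal epoxide 3, which hydroxide opens at its CH2, so C2 becomes R and C3 stays S, the 13S,14R pattern of the target.

Step 3
Reactants: 4 (2R,3S,6E,10E)-3,7,11,15-tetramethylhexadeca-6,10,14-triene-1,2,3-triol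
Product: 5 (2R,3S,6E,10E)-3-hydroxy-3,7,11,15-tetramethylhexadeca-6,10,14-triene-1,2-diyl diacetate
Conditions: Ac2O (2.5 equiv), pyridine, CH2Cl2, 0 °C to rt
Reagents that add atoms: acetic anhydride, CC(=O)OC(C)=O
Why: Selective acylation: the primary and secondary hydroxyls are acetylated while the hindered tertiary hydroxyl is inert without DMAP, and no stereocentre is touched.

Step 4
Reactants: 5 (2R,3S,6E,10E)-3-hydroxy-3,7,11,15-tetramethylhexadeca-6,10,14-triene-1,2-diyl diacetate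
Product: 6 (2R,3S,6E,10E)-3,7,11,15-tetramethyl-3-(triethylsilyloxy)hexadeca-6,10,14-triene-1,2-diyl diacetate
Conditions: Et3SiOTf, 2,6-lutidine, CH2Cl2, −78 to 0 °C
Reagents that add atoms: triethylsilyl trifluoromethanesulfonate, CC[Si](CC)(CC)OS(=O)(=O)C(F)(F)F
Why: Silyl triflate silylation of a tertiary alcohol: the bulky triethylsilyl ether masks the only free oxygen nucleophile of the side chain, which would otherwise capture the C8 cation of step 7 as a cyclic ether.

Step 5
Reactants: 6 (2R,3S,6E,10E)-3,7,11,15-tetramethyl-3-(triethylsilyloxy)hexadeca-6,10,14-triene-1,2-diyl diacetate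
Product: 7 (2R,3S,6E,10E,14E)-16-hydroxy-3,7,11,15-tetramethyl-3-(triethylsilyloxy)hexadeca-6,10,14-triene-1,2-diyl diacetate
Conditions: SeO2 (0.3 equiv), t-BuOOH (3 equiv), salicylic acid (0.1 equiv), CH2Cl2, rt
Reagents that add atoms: tert-butyl hydroperoxide, CC(C)(C)OO
Why: Catalytic SeO2 allylic oxidation (ene reaction then 2,3-sigmatropic shift): the terminal isopropylidene is the most accessible trisubstituted alkene and is oxidized at its E-methyl group, giving the (E)-allylic alcohol needed for step 6.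

Step 6
Reactants: 7 (2R,3S,6E,10E,14E)-16-hydroxy-3,7,11,15-tetramethyl-3-(triethylsilyloxy)hexadeca-6,10,14-triene-1,2-diyl diacetate
Product: 8 (2R,3S,6E,10E,14R,15R)-14,15-epoxy-16-hydroxy-3,7,11,15-tetramethyl-3-(triethylsilyloxy)hexadeca-6,10-diene-1,2-diyl diacetate
Conditions: Ti(OiPr)4 (10 mol%), D-(−)-diisopropyl tartrate (12 mol%), t-BuOOH, 4 Å sieves, CH2Cl2, −25 °C
Reagents that add atoms: tert-butyl hydroperoxide, CC(C)(C)OO
Why: Sharpless asymmetric epoxidation of a 2-methyl-2-alken-1-ol: D-(−)-tartrate gives the (14R,15R)-epoxide under reagent control, independent of the remote C2/C3 centres, and any minor enantiomer carried from step 1 becomes a separable diastereomer here.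

Step 7
Reactants: 8 (2R,3S,6E,10E,14R,15R)-14,15-epoxy-16-hydroxy-3,7,11,15-tetramethyl-3-(triethylsilyloxy)hexadeca-6,10-diene-1,2-diyl diacetate
Product: 11 (3R,4S,5S,8R,9S,13S,14R)-3,18-dihydroxy-13-(triethylsilyloxy)-ent-halim-1(10)-ene-14,15-diyl diacetate, via ent-labdan-8-yl cation 9 (not isolated), via ent-haliman-10-yl cation 10 (not isolated)
Conditions: MeAlCl2 (5 equiv), CH2Cl2, −78 to −30 °C; Et3N/MeOH quench; aq. KNaC4H4O6
Reagents that add atoms: none
Why: Proposed new method: MeAlCl2 turns the 18-OH into an alkoxy-AlCl2 group that activates the adjacent oxirane, and anti opening at C4 (inversion) by the two E-alkenes in a chair–chair fold closes ring A then ring B to the trans-fused cation 9 with the CH2O arm equatorial (4S,5S); because both oxygens are then locked in an aluminium 3,18-diolate chelate far from C8, the side chain has no π bond or free oxygen, and MeAlCl2 scavenges protons and chloride, the cation is expected to persist long enough for the antiperiplanar, suprafacial 1,2-H shift (H9 to C8, giving 8R) and 1,2-CH3 shift (C20 to C9, giving 9S) that relieve the 1,3-diaxial CH3-19/CH3-20 strain; the charge should stop at C10 because C5/C4 cations are destabilised by the C3/C18 oxygens, and irreversible loss of the exposed H-1 (H-5 is boxed in by the C4 chelate and by the C9 side chain on its own face) gives the 1(10)-ene; the closest known reaction types are the MeAlCl2-promoted epoxy-polyene bicyclization, the sequential 1,2-hydride/alkyl shifts of alkylaluminium halide zwitterions, and the Lewis acid-induced 1,2-H/1,2-CH3 shift of drimane and labdane 8-cations.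

Step 8
Reactants: 11 (3R,4S,5S,8R,9S,13S,14R)-3,18-dihydroxy-13-(triethylsilyloxy)-ent-halim-1(10)-ene-14,15-diyl diacetate
Product: 12 (3R,4S,5S,8R,9S,13S,14R)-3,18-O-thiocarbonyl-13-(triethylsilyloxy)-ent-halim-1(10)-ene-14,15-diyl diacetate (six-membered cyclic thionocarbonate across O3 and O18)
Conditions: 1,1'-thiocarbonyldiimidazole (1.5 equiv), DMAP (cat.), toluene, 90 °C
Reagents that add atoms: 1,1'-thiocarbonyldiimidazole, S=C(n1ccnc1)n1ccnc1
Why: Thiocarbonylation of a 1,3-diol: the equatorial 3-OH and the equatorial CH2OH on C4 close a six-membered cyclic thionocarbonate, which prepares the two C–O bonds for selective radical cleavage without touching a stereocentre.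

Step 9
Reactants: 12 (3R,4S,5S,8R,9S,13S,14R)-3,18-O-thiocarbonyl-13-(triethylsilyloxy)-ent-halim-1(10)-ene-14,15-diyl diacetate
Product: 14 (4S,5S,8R,9S,13S,14R)-13,18-dihydroxy-ent-halim-1(10)-ene-14,15-diyl diacetate, via S-stannyl thiocarbonate 13 (not isolated)
Conditions: Bu3SnH (3 equiv), AIBN (0.2 equiv), toluene, 110 °C; then HF·pyridine, THF, 0 °C to rt
Reagents that add atoms: none
Why: Barton-type radical deoxygenation of a cyclic thionocarbonate: the tin radical adds to sulfur and the ring fragments toward the more stable secondary C3 radical (not the primary neopentyl C18 radical), which Bu3SnH reduces to CH2, and HF·pyridine then cleaves the Sn–S bond (loss of COS) and the triethylsilyl ether in the same flask.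

Step 10
Reactants: 14 (4S,5S,8R,9S,13S,14R)-13,18-dihydroxy-ent-halim-1(10)-ene-14,15-diyl diacetate
Product: 16 (4S,5S,8R,9S,13S,14R)-14,15-diacetoxy-13-hydroxy-ent-halim-1(10)-en-18-oic acid, via 18-aldehyde 15 (not isolated)
Conditions: TEMPO (0.3 equiv), PhI(OAc)2 (2.5 equiv), MeCN/H2O (1:1), rt
Reagents that add atoms: water, O
Why: Oxoammonium (TEMPO) oxidation with PhI(OAc)2 in wet acetonitrile takes the only primary alcohol through aldehyde 15 and its hydrate to the acid, while the tertiary alcohol, the acetates and the hindered 1(10)-alkene do not react, so all six stereocentres reach the target unchanged.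

**Compound list**

1 | (2E,6E,10E)-geranylgeraniol | OC/C=C(\C)CC/C=C(\C)CC/C=C(\C)CCC=C(C)C | starting material
2 | [(2S,3S)-3-methyl-3-[(3E,7E)-4,8,12-trimethyltrideca-3,7,11-trien-1-yl]oxiran-2-yl]methanol | OC[C@@H]1O[C@@]1(C)CC/C=C(\C)CC/C=C(\C)CCC=C(C)C | intermediate
3 | (2S,5E,9E)-6,10,14-trimethyl-2-[(2R)-oxiran-2-yl]pentadeca-5,9,13-trien-2-ol (not isolated) | C1O[C@H]1[C@@](C)(O)CC/C=C(\C)CC/C=C(\C)CCC=C(C)C | intermediate
4 | (2R,3S,6E,10E)-3,7,11,15-tetramethylhexadeca-6,10,14-triene-1,2,3-triol | OC[C@@H](O)[C@@](C)(O)CC/C=C(\C)CC/C=C(\C)CCC=C(C)C | intermediate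
5 | (2R,3S,6E,10E)-3-hydroxy-3,7,11,15-tetramethylhexadeca-6,10,14-triene-1,2-diyl diacetate | CC(=O)OC[C@@H](OC(C)=O)[C@@](C)(O)CC/C=C(\C)CC/C=C(\C)CCC=C(C)C | intermediate
6 | (2R,3S,6E,10E)-3,7,11,15-tetramethyl-3-(triethylsilyloxy)hexadeca-6,10,14-triene-1,2-diyl diacetate | CC(=O)OC[C@@H](OC(C)=O)[C@@](C)(O[Si](CC)(CC)CC)CC/C=C(\C)CC/C=C(\C)CCC=C(C)C | intermediate
7 | (2R,3S,6E,10E,14E)-16-hydroxy-3,7,11,15-tetramethyl-3-(triethylsilyloxy)hexadeca-6,10,14-triene-1,2-diyl diacetate | CC(=O)OC[C@@H](OC(C)=O)[C@@](C)(O[Si](CC)(CC)CC)CC/C=C(\C)CC/C=C(\C)CC/C=C(\C)CO | intermediate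
8 | (2R,3S,6E,10E,14R,15R)-14,15-epoxy-16-hydroxy-3,7,11,15-tetramethyl-3-(triethylsilyloxy)hexadeca-6,10-diene-1,2-diyl diacetate | CC(=O)OC[C@@H](OC(C)=O)[C@@](C)(O[Si](CC)(CC)CC)CC/C=C(\C)CC/C=C(\C)CC[C@H]1O[C@]1(C)CO | intermediate
9 | (3R,4S,5S,9R,10S,13S,14R)-14,15-diacetoxy-3,18-dihydroxy-13-(triethylsilyloxy)-ent-labdan-8-ylium, trans-fused, drawn as the free diol (O3 and O18 are aluminium-bound in the flask; not isolated) | CC(=O)OC[C@@H](OC(C)=O)[C@@](C)(O[Si](CC)(CC)CC)CC[C@@H]1[C+](C)CC[C@@H]2[C@@](C)(CO)[C@H](O)CC[C@@]12C | intermediate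
10 | (3R,4S,5S,8R,9R,13S,14R)-14,15-diacetoxy-3,18-dihydroxy-13-(triethylsilyloxy)-ent-haliman-10-ylium, drawn as the free diol (not isolated) | CC(=O)OC[C@@H](OC(C)=O)[C@@](C)(O[Si](CC)(CC)CC)CC[C@]1(C)[C+]2CC[C@@H](O)[C@](C)(CO)[C@H]2CC[C@H]1C | intermediate
11 | (3R,4S,5S,8R,9S,13S,14R)-3,18-dihydroxy-13-(triethylsilyloxy)-ent-halim-1(10)-ene-14,15-diyl diacetate | CC(=O)OC[C@@H](OC(C)=O)[C@@](C)(O[Si](CC)(CC)CC)CC[C@]1(C)C2=CC[C@@H](O)[C@](C)(CO)[C@H]2CC[C@H]1C | intermediate
12 | (3R,4S,5S,8R,9S,13S,14R)-3,18-O-thiocarbonyl-13-(triethylsilyloxy)-ent-halim-1(10)-ene-14,15-diyl diacetate | CC(=O)OC[C@@H](OC(C)=O)[C@@](C)(O[Si](CC)(CC)CC)CC[C@]1(C)C2=CC[C@H]3OC(=S)OC[C@]3(C)[C@H]2CC[C@H]1C | intermediate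
13 | S-tributylstannyl O-[(4S,5S,8R,9S,13S,14R)-14,15-diacetoxy-13-(triethylsilyloxy)-ent-halim-1(10)-en-18-yl] thiocarbonate (not isolated) | CC(=O)OC[C@@H](OC(C)=O)[C@@](C)(O[Si](CC)(CC)CC)CC[C@]1(C)C2=CCC[C@](C)(COC(=O)S[Sn](CCCC)(CCCC)CCCC)[C@H]2CC[C@H]1C | intermediate
14 | (4S,5S,8R,9S,13S,14R)-13,18-dihydroxy-ent-halim-1(10)-ene-14,15-diyl diacetate | CC(=O)OC[C@@H](OC(C)=O)[C@@](C)(O)CC[C@]1(C)C2=CCC[C@](C)(CO)[C@H]2CC[C@H]1C | intermediate
15 | (4S,5S,8R,9S,13S,14R)-14,15-diacetoxy-13-hydroxy-ent-halim-1(10)-en-18-al (not isolated) | CC(=O)OC[C@@H](OC(C)=O)[C@@](C)(O)CC[C@]1(C)C2=CCC[C@](C)(C=O)[C@H]2CC[C@H]1C | intermediate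
16 | (4S,5S,8R,9S,13S,14R)-14,15-diacetoxy-13-hydroxy-ent-halim-1(10)-en-18-oic acid (CNP0224606.2) | CC(=O)OC[C@@H](OC(C)=O)[C@@](C)(O)CC[C@]1(C)C2=CCC[C@](C)(C(=O)O)[C@H]2CC[C@H]1C | target

**Step count**

Total steps: 10. Longest linear sequence: 10 steps (1 to 16; the route is fully linear).

**Steps most likely to fail, with fallbacks**

Step 7 (cascade) is by far the largest risk. It can stop at the ordinary labdane olefins, or it can lose H-5 instead of H-1 and give the 5(10)-ene, which is probably the thermodynamically preferred olefin. The fallback sets out from 8 and returns at 11, and separates the events. Quench the MeAlCl2 cyclization at −94 °C after a few minutes and isolate the normal bicyclization product, (3R,4S,5S,9R,10S,13S,14R)-3,18-dihydroxy-13-(triethylsilyloxy)-ent-labd-7-ene-14,15-diyl diacetate F1 (its 8(17) isomer behaves the same). Treat it with BF3·OEt2 in CH2Cl2 (−50 to −10 °C): the 1,2-H/1,2-CH3 shifts now run under equilibrating conditions and the free 18-hydroxyl captures C10 on the face of H-5, so all olefin isomers funnel into the cis-fused (3R,4S,5R,8R,9S,10R,13S,14R)-10,18-epoxy-3-hydroxy-13-(triethylsilyloxy)-ent-halimane-14,15-diyl diacetate F2. Open this ether with Me3SiOTf and 2,6-di-tert-butyl-4-methylpyridine (−78 to −30 °C). In F2 the C10–O bond is anti-periplanar to an axial H-1 and syn to H-5, and the hindered base is meant to take the exposed C1 proton, giving the 3,18-bis(trimethylsilyl) ether of 11 F3. This eliminative opening is itself unproven. Citric acid/MeOH then removes both trimethylsilyl groups to give 11, and any 5(10)-ene is returned to F2 with BF3·OEt2 and recycled.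

Step 9 (radical deoxygenation) depends on the thionocarbonate fragmenting toward C3 and on the secondary radical being reduced before it rearranges. The fallback sets out from 11 and returns at 14, and removes the regiochemical choice. Silylate the primary hydroxyl with tBuMe2SiCl/imidazole to the 18-O-tert-butyldimethylsilyl ether of 11 F4. Convert the remaining 3-OH with 1,1'-thiocarbonyldiimidazole into the 3-O-(imidazol-1-ylthiocarbonyl) derivative F5. Reduce with Bu3SnH/AIBN (ordinary Barton–McCombie) to the 3-deoxy 13-O-triethylsilyl 18-O-tert-butyldimethylsilyl compound F6. HF·pyridine then removes both silyl groups to give 14.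

Step 5 (SeO2 oxidation) is low-yielding: it leaves unreacted 6, over-oxidizes to the enal and touches the internal methyl groups. The fallback sets out from 6 and returns at 7, and builds the oxidized terminus by cleavage and olefination. NBS in aqueous THF gives the terminal bromohydrin, (2R,3S,6E,10E)-14-bromo-15-hydroxy-3,7,11,15-tetramethyl-3-(triethylsilyloxy)hexadeca-6,10-diene-1,2-diyl diacetate F7. DBU closes it to the 14,15-epoxide F8 (the acetates survive). HIO4 in THF/ether cleaves the epoxide to the trisnor aldehyde, (2R,3S,6E,10E)-3,7,11-trimethyl-14-oxo-3-(triethylsilyloxy)tetradeca-6,10-diene-1,2-diyl diacetate F9. Wittig reaction with Ph3P=C(CH3)CHO gives the (14E)-16-oxo enal F10, and NaBH4/CeCl3·7H2O at −20 °C reduces it to 7.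

Further compounds

F1 | step 7 | (3R,4S,5S,9R,10S,13S,14R)-3,18-dihydroxy-13-(triethylsilyloxy)-ent-labd-7-ene-14,15-diyl diacetate | CC(=O)OC[C@@H](OC(C)=O)[C@@](C)(O[Si](CC)(CC)CC)CC[C@@H]1C(C)=CC[C@@H]2[C@@](C)(CO)[C@H](O)CC[C@@]12C
F2 | step 7 | (3R,4S,5R,8R,9S,10R,13S,14R)-10,18-epoxy-3-hydroxy-13-(triethylsilyloxy)-ent-halimane-14,15-diyl diacetate | CC(=O)OC[C@@H](OC(C)=O)[C@@](C)(O[Si](CC)(CC)CC)CC[C@]1(C)[C@@]23CC[C@@H](O)[C@](C)(CO3)[C@H]2CC[C@H]1C
F3 | step 7 | (3R,4S,5S,8R,9S,13S,14R)-13-(triethylsilyloxy)-3,18-bis(trimethylsilyloxy)-ent-halim-1(10)-ene-14,15-diyl diacetate | CC(=O)OC[C@@H](OC(C)=O)[C@@](C)(O[Si](CC)(CC)CC)CC[C@]1(C)C2=CC[C@@H](O[Si](C)(C)C)[C@](C)(CO[Si](C)(C)C)[C@H]2CC[C@H]1C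
F4 | step 9 | (3R,4S,5S,8R,9S,13S,14R)-18-(tert-butyldimethylsilyloxy)-3-hydroxy-13-(triethylsilyloxy)-ent-halim-1(10)-ene-14,15-diyl diacetate | CC(=O)OC[C@@H](OC(C)=O)[C@@](C)(O[Si](CC)(CC)CC)CC[C@]1(C)C2=CC[C@@H](O)[C@](C)(CO[Si](C)(C)C(C)(C)C)[C@H]2CC[C@H]1C
F5 | step 9 | (3R,4S,5S,8R,9S,13S,14R)-18-(tert-butyldimethylsilyloxy)-3-(imidazol-1-ylthiocarbonyloxy)-13-(triethylsilyloxy)-ent-halim-1(10)-ene-14,15-diyl diacetate | CC(=O)OC[C@@H](OC(C)=O)[C@@](C)(O[Si](CC)(CC)CC)CC[C@]1(C)C2=CC[C@@H](OC(=S)n3ccnc3)[C@](C)(CO[Si](C)(C)C(C)(C)C)[C@H]2CC[C@H]1C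
F6 | step 9 | (4S,5S,8R,9S,13S,14R)-18-(tert-butyldimethylsilyloxy)-13-(triethylsilyloxy)-ent-halim-1(10)-ene-14,15-diyl diacetate | CC(=O)OC[C@@H](OC(C)=O)[C@@](C)(O[Si](CC)(CC)CC)CC[C@]1(C)C2=CCC[C@](C)(CO[Si](C)(C)C(C)(C)C)[C@H]2CC[C@H]1C
F7 | step 5 | (2R,3S,6E,10E)-14-bromo-15-hydroxy-3,7,11,15-tetramethyl-3-(triethylsilyloxy)hexadeca-6,10-diene-1,2-diyl diacetate (both C14 epimers) | CC(=O)OC[C@@H](OC(C)=O)[C@@](C)(O[Si](CC)(CC)CC)CC/C=C(\C)CC/C=C(\C)CCC(Br)C(C)(C)O
F8 | step 5 | (2R,3S,6E,10E)-14,15-epoxy-3,7,11,15-tetramethyl-3-(triethylsilyloxy)hexadeca-6,10-diene-1,2-diyl diacetate (both C14 epimers) | CC(=O)OC[C@@H](OC(C)=O)[C@@](C)(O[Si](CC)(CC)CC)CC/C=C(\C)CC/C=C(\C)CCC1OC1(C)C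
F9 | step 5 | (2R,3S,6E,10E)-3,7,11-trimethyl-14-oxo-3-(triethylsilyloxy)tetradeca-6,10-diene-1,2-diyl diacetate | CC(=O)OC[C@@H](OC(C)=O)[C@@](C)(O[Si](CC)(CC)CC)CC/C=C(\C)CC/C=C(\C)CCC=O
F10 | step 5 | (2R,3S,6E,10E,14E)-3,7,11,15-tetramethyl-16-oxo-3-(triethylsilyloxy)hexadeca-6,10,14-triene-1,2-diyl diacetate | CC(=O)OC[C@@H](OC(C)=O)[C@@](C)(O[Si](CC)(CC)CC)CC/C=C(\C)CC/C=C(\C)CC/C=C(\C)C=O
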